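## Retrosynthetic overview

- **Feature:** the C5–C10 ring fusion is cis (H-5 and C10–CH3 on one face). On ring B the contiguous C8–C9–C10 carry C8–CH3, the C9–C11 chain and C10–CH3 on the convex β face, with 8-OH in the fold. Chair–chair polyene cyclisation and the sclareolide pool both give trans fusion and are set aside.
- **C12–C13:** Suzuki union of a C16 bicyclic primary boronate with a C14 (E)-vinyl iodide made from geranylacetone. All three E-alkenes are fixed before the union.
- **C9–C11 (key):** a C9 radical from the 8α-hydroxy-9-bromide adds to vinyl-Bpin on the convex face. C8–O and C9–Br come from anti bromohydrin formation on the Δ8 alkene.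
- **C10–CH3 and C8–CH3:** cuprate addition, enol triflate trapping and methyl coupling on a Δ9(10)-8-ketone. C5 is set by catalytic enantioselective β,γ→α,β isomerisation and is the only stereocentre that is not relayed.
- **Rings:** none is closed. Both are bought as 6-methoxy-2-tetralone. Ring A is its saturated ring (C3 ketone, C4 gem-dimethylated). Ring B is the anisole ring, dearomatised by Birch reduction.

Key step: step 9

Assumption: the SMILES is read literally as (5S,8R,9R,10S), which puts H-5 and C10–CH3 on the same face (cis-decalin); polypodane numbering is used and β is the face of C10–CH3.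

## Route

Step 1
Reactants: 1 6-methoxy-2-tetralone
Product: 2 6-methoxy-1,1-dimethyl-3,4-dihydronaphthalen-2(1H)-one
Conditions: KOt-Bu (2.2 equiv), MeI (2.5 equiv), THF, 0 °C to rt
Reagents that add atoms: iodomethane, CI
Why: Double enolate C-alkylation at the benzylic, α-keto CH2, the most acidic site of a 2-tetralone; this carbon becomes C4 with its gem-dimethyl group.

Step 2
Reactants: 2 6-methoxy-1,1-dimethyl-3,4-dihydronaphthalen-2(1H)-one
Product: 3 ethylene ketal of 2 (future C3 masked as a 1,3-dioxolane)
Conditions: HOCH2CH2OH, p-TsOH (cat.), toluene, reflux, Dean–Stark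
Reagents that add atoms: ethylene glycol, OCCO
Why: Acid-catalysed ketalisation protects the future C3 ketone against dissolving metal and organometallic reagents.

Step 3
Reactants: 3 ethylene ketal of 2
Product: 5 achiral 8-oxo-Δ5(10)-octalin 3-ethylene ketal (β,γ-enone), via dihydroanisole 4 (not isolated)
Conditions: Li, NH3(l), t-BuOH, THF, −78 to −33 °C; then (CO2H)2, MeOH–H2O, rt
Reagents that add atoms: water, O
Why: Birch reduction of the anisole ring should give the 2,5-dihydroanisole with the tetrasubstituted C5=C10 bond, and mild enol ether hydrolysis frees the C8 ketone without conjugation or loss of the dioxolane.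

Step 4
Reactants: 5 8-oxo-Δ5(10)-octalin 3-ethylene ketal
Product: 6 (5S)-8-oxo-Δ9(10)-octalin 3-ethylene ketal (α,β-enone, H-5 β)
Conditions: 9-amino-9-deoxy-epi-cinchona primary–tertiary diamine (10 mol %, the pseudoenantiomer that gives 5S), carboxylic acid co-catalyst (20 mol %), toluene, rt
Reagents that add atoms: none
Why: Enantioselective β,γ→α,β olefin isomerisation by cooperative iminium–base (dienamine) catalysis, a type established for Birch-derived cyclohex-3-enones; the chiral ammonium protonates C5 of the dienamine on one face and sets 5S.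

Step 5
Reactants: 6 (5S)-8-oxo-Δ9(10)-octalin 3-ethylene ketal
Product: 8 cis-fused enol triflate (5β-H; 10β-CH3; C8–OTf; C8=C9), via lithium enolate 7 (not isolated)
Conditions: Me2CuLi (from CuI and MeLi), Et2O, 0 °C; then PhNTf2, THF–DMPU, 0 °C to rt
Reagents that add atoms: lithium dimethylcuprate, [Li+].C[Cu-]C; N-phenylbis(trifluoromethanesulfonimide), O=S(=O)(N(c1ccccc1)S(=O)(=O)C(F)(F)F)C(F)(F)F
Why: Gilman conjugate addition to an octalone attacks C10 axially and anti to the C5–C4 bond (the C4 gem-dimethyl blocks the α face), which places C10–CH3 cis to H-5, and the regiodefined C8–C9 enolate is trapped as its triflate.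

Step 6
Reactants: 8 cis-fused enol triflate
Product: 9 cis-fused 4,4,8,10-tetramethyl-Δ8-octalin 3-ethylene ketal (5β-H, 10β-CH3)
Conditions: MeMgBr, Fe(acac)3 (5 mol %), THF–NMP, −30 to 0 °C
Reagents that add atoms: methylmagnesium bromide, C[Mg]Br
Why: Iron-catalysed (Kochi-type) cross-coupling of an alkenyl triflate with MeMgBr installs C8–CH3 and keeps the double bond at C8=C9.

Step 7
Reactants: 9 Δ8-octalin 3-ethylene ketal
Product: 10 cis-fused 4,4,8,10-tetramethyl-Δ8-octal-3-one (5β-H, 10β-CH3)
Conditions: 2 M HCl, THF, rt
Reagents that add atoms: water, O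
Why: Acid-catalysed ketal hydrolysis, helped by strain relief next to quaternary C4; the trisubstituted alkene and the two set stereocentres are not touched.

Step 8
Reactants: 10 cis-fused Δ8-octal-3-one
Product: 11 9β-bromo-8α-hydroxy-4,4,8β,10β-tetramethyl-cis-decal-3-one (5β-H)
Conditions: NBS (1.05 equiv), THF–H2O, 0 °C, dark
Reagents that add atoms: N-bromosuccinimide, O=C1CCC(=O)N1Br; water, O
Why: Bromohydrin formation, in which the bromonium ion sits on the convex β face and water opens it at tertiary C8 from the α face (Markovnikov, trans-diaxial, Fürst–Plattner), setting 8α-OH/8β-CH3 and leaving a 9β-bromide.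

Step 9
Reactants: 11 9β-bromo-8α-hydroxy ketone
Product: 12 9β-[2-(pinacolatoboryl)ethyl]-8α-hydroxy-4,4,8β,10β-tetramethyl-cis-decal-3-one (5β-H, 9α-H)
Conditions: CH2=CH–Bpin (5 equiv), (TMS)3SiH (slow addition), AIBN (cat.), PhH, 80 °C
Reagents that add atoms: vinylboronic acid pinacol ester, C=CB1OC(C)(C)C(C)(C)O1
Why: (TMS)3Si• abstracts bromine from 11, the secondary C9 radical adds to the CH2 terminus of vinyl-Bpin, and the boron-stabilised C12 radical takes hydrogen from the silane to carry the chain. The closest known type is the reductive Giese addition of alkyl halides to vinyl boronic esters. No ring is closed; the step makes C9–C11, the most congested bond of the target (between quaternary C10 and fully substituted C8), through an early, long-bond transition state that tolerates crowding where SN2 opening or enolate alkylation would not. The C9 radical is planar, so the bromide configuration is irrelevant. In the favoured cis-decalin conformer (C4 equatorial on ring B, enforced by the gem-dimethyl group) the α face of C9 lies in the fold between the axial C10–C1 and C8–OH bonds, so the acceptor should enter from the convex β face and give the 9β chain trans to 8α-OH. Addition must outrun hydrogen transfer to C9, which excess acceptor and slow silane addition secure; bromine abstraction is far faster than silyl radical attack on the hindered C3 ketone, and a β-hydroxyalkyl radical does not expel OH.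

Step 10
Reactants: 13 (E)-geranylacetone
Product: 15 (E)-6,10-dimethylundeca-5,9-dien-1-yne, via enol phosphate 14 (not isolated)
Conditions: LDA, THF, −78 °C; ClP(O)(OEt)2; then LDA (2.3 equiv), −78 °C to rt; H2O
Reagents that add atoms: diethyl chlorophosphate, CCOP(=O)(Cl)OCC (its atoms stay in 14 only and are lost again in 15)
Why: Kinetic enolate O-phosphorylation followed by base-induced elimination of the enol phosphate converts the methyl ketone into the terminal alkyne (C13≡C14) and leaves the E-alkene unchanged.

Step 11
Reactants: 15 (E)-6,10-dimethylundeca-5,9-dien-1-yne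
Product: 16 (2E,6E)-2,6-dimethylundeca-2,6-dien-10-yn-1-ol
Conditions: SeO2 (cat.), t-BuOOH, CH2Cl2, 0 °C
Reagents that add atoms: selenium dioxide (oxygen carrier), O=[Se]=O; tert-butyl hydroperoxide (terminal oxidant), CC(C)(C)OO
Why: SeO2/t-BuOOH allylic oxidation (ene reaction, then [2,3]-shift) prefers the terminal isopropylidene unit and its (E)-methyl group over the internal alkene and the propargylic CH2.

Step 12
Reactants: 16 (2E,6E)-2,6-dimethylundeca-2,6-dien-10-yn-1-ol
Product: 18 (2E,6E,10E)-11-iodo-2,6,10-trimethylundeca-2,6,10-trien-1-ol, via alkenylalane 17 (not isolated)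
Conditions: Me3Al (3.5 equiv), Cp2ZrCl2 (0.3 equiv), CH2Cl2, 0 °C to rt; then I2, THF, −30 °C; aqueous work-up
Reagents that add atoms: trimethylaluminium, C[Al](C)C; iodine, II
Why: Negishi zirconium-catalysed syn-carboalumination puts CH3 on C14 and Al on C13, and iodinolysis with retention gives the (E)-vinyl iodide; the alcohol travels as its aluminium alkoxide.

Step 13
Reactants: 12 bicyclic primary boronate; 18 (E)-vinyl iodide
Product: 19 (5S,8R,9R,10S)-8,30-dihydroxypolypoda-13E,17E,21E-trien-3-one
Conditions: Pd(OAc)2 (5 mol %), RuPhos (10 mol %), K3PO4, toluene–H2O, 80 °C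
Reagents that add atoms: none
Why: Suzuki–Miyaura coupling of a primary alkyl pinacol boronate with an alkenyl iodide forms C12–C13 with retention of the E geometry and tolerates the ketone and both free alcohols.

Step 14
Reactants: 19 diol ketone
Product: 20 target
Conditions: Ac2O, pyridine, DMAP (cat.), CH2Cl2, 0 °C
Reagents that add atoms: acetic anhydride, CC(=O)OC(C)=O
Why: Chemoselective O-acylation of the primary allylic alcohol; the hindered tertiary 8-OH is inert under these conditions.

## Compound list

| No. | Name | SMILES | Role |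
|---|---|---|---|
| 1 | 6-methoxy-2-tetralone | COc1ccc2c(c1)CCC(=O)C2 | starting material |
| 2 | 6-methoxy-1,1-dimethyl-3,4-dihydronaphthalen-2(1H)-one | COc1ccc2c(c1)CCC(=O)C2(C)C | intermediate |
| 3 | ethylene ketal of 2 | COc1ccc2c(c1)CCC1(OCCO1)C2(C)C | intermediate |
| 4 | dihydroanisole (C8(OMe)=C7, C5=C10) | COC1=CCC2=C(C1)CCC1(OCCO1)C2(C)C | intermediate |
| 5 | 8-oxo-Δ5(10)-octalin 3-ethylene ketal | O=C1CCC2=C(C1)CCC1(OCCO1)C2(C)C | intermediate |
| 6 | (5S)-8-oxo-Δ9(10)-octalin 3-ethylene ketal | O=C1C=C2CCC3(OCCO3)C(C)(C)[C@H]2CC1 | intermediate |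
| 7 | lithium C8–C9 enolate, cis-fused, 10β-CH3 | [Li+].[O-]C1=C[C@@]2(C)CCC3(OCCO3)C(C)(C)[C@H]2CC1 | intermediate |
| 8 | cis-fused enol triflate | O=S(=O)(OC1=C[C@@]2(C)CCC3(OCCO3)C(C)(C)[C@H]2CC1)C(F)(F)F | intermediate |
| 9 | cis-fused 4,4,8,10-tetramethyl-Δ8-octalin 3-ethylene ketal | CC1=C[C@@]2(C)CCC3(OCCO3)C(C)(C)[C@H]2CC1 | intermediate |
| 10 | cis-fused 4,4,8,10-tetramethyl-Δ8-octal-3-one | CC1=C[C@@]2(C)CCC(=O)C(C)(C)[C@H]2CC1 | intermediate |
| 11 | 9β-bromo-8α-hydroxy ketone | Br[C@@H]1[C@@]2(C)CCC(=O)C(C)(C)[C@H]2CC[C@@]1(C)O | intermediate |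
| 12 | 9β-(2-Bpin-ethyl)-8α-hydroxy ketone | CC1(C)OB(CC[C@@H]2[C@@]3(C)CCC(=O)C(C)(C)[C@H]3CC[C@@]2(C)O)OC1(C)C | intermediate |
| 13 | (E)-geranylacetone | CC(=O)CC/C=C(\C)CCC=C(C)C | starting material |
| 14 | enol diethyl phosphate of 13 | C=C(CC/C=C(\C)CCC=C(C)C)OP(=O)(OCC)OCC | intermediate |
| 15 | (E)-6,10-dimethylundeca-5,9-dien-1-yne | C#CCC/C=C(\C)CCC=C(C)C | intermediate |
| 16 | (2E,6E)-2,6-dimethylundeca-2,6-dien-10-yn-1-ol | OC/C(C)=C/CC/C(C)=C/CCC#C | intermediate |
| 17 | (E)-alkenylalane, O-aluminium alkoxide | C[Al](C)OC/C(C)=C/CC/C(C)=C/CC/C(C)=C/[Al](C)C | intermediate |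
| 18 | (2E,6E,10E)-11-iodo-2,6,10-trimethylundeca-2,6,10-trien-1-ol | OC/C(C)=C/CC/C(C)=C/CC/C(C)=C/I | intermediate |
| 19 | (5S,8R,9R,10S)-8,30-dihydroxypolypoda-13E,17E,21E-trien-3-one | OC/C(C)=C/CC/C(C)=C/CC/C(C)=C/CC[C@@H]1[C@@]2(C)CCC(=O)C(C)(C)[C@H]2CC[C@@]1(C)O | intermediate |
| 20 | target | CC(=O)OC/C(C)=C/CC/C(C)=C/CC/C(C)=C/CC[C@@H]1[C@@]2(C)CCC(=O)C(C)(C)[C@H]2CC[C@@]1(C)O | target |

## Step count and risks

- Total step count: 14
- Longest linear sequence: 11 (steps 1–9, 13, 14)

**Step 9.**
- Risk: the crowded C9 radical may take hydrogen from the silane before it adds to the moderately reactive acceptor. Facial control may also erode if ring B reacts through its other chair.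
- Fallback, from 11 back to 12: the bond is made by metal capture of the radical instead of conjugate addition. Silyl-radical-mediated nickel/photoredox cross-electrophile coupling of 11 with vinyl bromide should give the 9β-vinyl carbinol F1. The conditions are (TMS)3SiH, an Ir photocatalyst, NiCl2·dtbbpy, Na2CO3, DME and blue light.
- Iridium-catalysed anti-Markovnikov hydroboration of F1 with pinacolborane then returns to 12.

**Step 4.**
- Risk: enantiofacial control of proton transfer may be poor, because C5 of this dienamine is fully substituted and sits next to quaternary C4.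
- Fallback, from 5 back to 6: 5 is conjugated without a chiral catalyst (DBU, CH2Cl2). This gives 6 together with its enantiomer, the (5R)-enone F2.
- The pair is resolved by preparative chromatography on a chiral phase.
- F2 is re-equilibrated with DBU through the achiral dienolate and recycled, and the route is re-entered at 6.

**Step 8.**
- Risk: anti selectivity may be lost through an open C8 cation, or allylic bromination may compete at the hindered alkene.
- Fallback, from 10 back to 12: hydroxyselenenylation with N-(phenylseleno)phthalimide, H2O and catalytic CSA in CH2Cl2. This runs through a reversibly formed seleniranium ion.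
- It should settle on the Markovnikov anti adduct, the 8α-hydroxy-9β-phenylselenide F3.
- F3 serves directly as the C9 radical precursor under the conditions of step 9 and returns to 12.

## Further compounds

F1 | step 9 | 9β-vinyl-8α-hydroxy-4,4,8β,10β-tetramethyl-cis-decal-3-one | C=C[C@@H]1[C@@]2(C)CCC(=O)C(C)(C)[C@H]2CC[C@@]1(C)O
F2 | step 4 | (5R)-8-oxo-Δ9(10)-octalin 3-ethylene ketal (enantiomer of 6) | O=C1C=C2CCC3(OCCO3)C(C)(C)[C@@H]2CC1
F3 | step 8 | 8α-hydroxy-9β-(phenylselanyl)-4,4,8β,10β-tetramethyl-cis-decal-3-one | c1ccccc1[Se][C@@H]1[C@@]2(C)CCC(=O)C(C)(C)[C@H]2CC[C@@]1(C)O
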